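**Plan**

- Retrosynthesis cuts N4–C9a first (with C5 as a lactam carbonyl) by an intramolecular Schmidt ring expansion. This is possible because N4 joins the quaternary ring-fusion carbon C9a to C5 inside the fused pyrrolidine and azepane rings while C3 lies three carbons from C9a; the C9a–N4–C5(=O) unit is the retron of a cyclohexanone-to-caprolactam nitrogen insertion on a cis-hydrindan-4-one.
- Further cuts: C3–N (azide displacement) and C3–C18 (vinylogous aldol) for the side-chain lactone; C13–Me, C13–O, O11–C14 and C12–C13 for the fused lactone; C9=C10 (aldol condensation) and both exocyclic C9a–C bonds of a 2,2-disubstituted cyclohexane-1,3-dione.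
- Forward order of rings: cyclohexane (dione) → cyclopentenone (hydration/aldol) → cis-fused γ-lactone → side-chain butenolide → pyrrolidine and azepane together in the Schmidt step; the lactam carbonyl is then removed.
- Stereochemistry: C9a from a catalyst-controlled desymmetrising reduction, carried with retention through the Schmidt shift; C12 by alkylation anti to the C5 branch; C11 by hydride anti to the C12 arm; C9 and C10 by hydroxyl-directed syn hydrogenation; C13 by convex-face methylation; C3/C18 by a catalyst-controlled anti vinylogous aldol; C20 by butenolide hydrogenation; C3 inverted by azide.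

Key step: step 19

Remark on locants: the target's locants are used throughout (pyrrolo[1,2-a]azepine C1–C3, N4, C5–C9, C9a; cyclopentane C10 (ethyl), C11 (O), C12; fused lactone C13 (Me, OH), C14 (C=O); side-chain lactone C18 (CH–O), C19, C20 (CHMe), C21 (C=O)). β is the cyclopentane face carrying C1 on C9a; α is the face carrying C5.

Assumption: in step 3 the hydroxyl is taken to form cis to the pentynyl chain. If the opposite diastereomer prevails, the enantiomeric catalyst gives the C5 epimer with the same C9a configuration, which serves equally because C5 is oxidised in step 14.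

Step 1
Reactants: 1 cyclohexane-1,3-dione; 2 3-(benzyloxy)propanal
Product: 3 2-[3-(benzyloxy)propyl]cyclohexane-1,3-dione
Conditions: Hantzsch ester (1.0 equiv), L-proline (10 mol %), CH2Cl2, rt
Reagents that add atoms: none
Why: Knoevenagel condensation followed by in situ conjugate transfer hydrogenation of the alkylidene dione (three-component reductive alkylation) should give clean mono-C-alkylation, which direct alkylation with an unactivated halide does not.

Step 2
Reactants: 3 2-[3-(benzyloxy)propyl]cyclohexane-1,3-dione; 4 1-bromopent-2-yne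
Product: 5 2-[3-(benzyloxy)propyl]-2-(pent-2-yn-1-yl)cyclohexane-1,3-dione
Conditions: KOH (1.05 equiv), H2O/dioxane, 50 °C
Reagents that add atoms: none
Why: C-alkylation of the 2-alkyl-1,3-dione enolate with a propargylic bromide in a protic medium (which favours C- over O-alkylation) should build the prochiral quaternary carbon C9a with both chains.

Step 3
Reactants: 5 2-[3-(benzyloxy)propyl]-2-(pent-2-yn-1-yl)cyclohexane-1,3-dione
Product: 6 (2R,3R)-2-[3-(benzyloxy)propyl]-3-hydroxy-2-(pent-2-yn-1-yl)cyclohexan-1-one
Conditions: (S)-2-methyl-CBS-oxazaborolidine (20 mol %), catecholborane (1.2 equiv), toluene, −60 °C; MeOH, then aq. NaHCO3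
Reagents that add atoms: none
Why: Corey–Bakshi–Shibata reduction used as a desymmetrising mono-reduction of a 2,2-disubstituted 1,3-dione: the catalyst fixes the carbinol as R (quaternary carbon as the large group), and hydride delivery trans to the axial, slimmer pentynyl chain selects the carbonyl, which together should set C9a.

Step 4
Reactants: 6 (2R,3R)-2-[3-(benzyloxy)propyl]-3-hydroxy-2-(pent-2-yn-1-yl)cyclohexan-1-one
Product: 7 (2R,3R)-3-(benzyloxy)-2-[3-(benzyloxy)propyl]-2-(pent-2-yn-1-yl)cyclohexan-1-one
Conditions: benzyl 2,2,2-trichloroacetimidate (1.5 equiv), TfOH (5 mol %), CH2Cl2/cyclohexane, 0 °C → rt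
Reagents that add atoms: benzyl 2,2,2-trichloroacetimidate, ClC(Cl)(Cl)C(=N)OCc1ccccc1
Why: acid-catalysed imidate benzylation avoids the basic conditions under which this β-hydroxy ketone could undergo retro-aldol cleavage, and masks the future C5 ketone as an ether that leaves later together with the C3 benzyl ether.

Step 5
Reactants: 7 (2R,3R)-3-(benzyloxy)-2-[3-(benzyloxy)propyl]-2-(pent-2-yn-1-yl)cyclohexan-1-one
Product: 9 (7R,7aS)-7-(benzyloxy)-7a-[3-(benzyloxy)propyl]-3-ethyl-1,4,5,6,7,7a-hexahydro-2H-inden-2-one, via 2-oxopentyl diketone 8 (not isolated)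
Conditions: NaAuCl4·2H2O (5 mol %), MeOH/H2O, 65 °C; then KOH (2 equiv), 65 °C
Reagents that add atoms: water, O
Why: carbonyl-assisted Markovnikov hydration (5-exo-dig attack of the ketone oxygen on the gold-activated alkyne) places the new ketone at C11, and base-mediated intramolecular aldol condensation of the resulting 1,4-diketone (C10 onto the only ring ketone, C9) should close the cyclopentenone.

Step 6
Reactants: 9 bicyclic enone; 10 tert-butyl bromoacetate
Product: 11 C12-alkylated enone (9 with a CH2CO2t-Bu arm on C12, β, cis to the 3-benzyloxypropyl chain)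
Conditions: LiN(i-Pr)2 (1.1 equiv), THF, −78 °C; DMPU, then 10, −78 → −40 °C
Reagents that add atoms: none
Why: kinetic α′-deprotonation gives the cross-conjugated dienolate, whose alkylation at C12 should occur anti to the bulkier secondary C5(OBn) branch on the adjacent quaternary carbon, that is, cis to the primary C1 chain.

Step 7
Reactants: 11 C12-alkylated enone
Product: 12 allylic alcohol (11 with the ketone reduced to 11β-OH, cis to the C12 arm)
Conditions: NaBH4, CeCl3·7H2O, MeOH, −40 °C
Reagents that add atoms: none
Why: Luche 1,2-reduction with hydride entering anti to the adjacent C12 arm should give the 11β-alcohol, while the tert-butyl ester prevents premature lactonisation.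

Step 8
Reactants: 12 allylic alcohol
Product: 13 cis-hydrindanol (12 with C9=C10 saturated; 9-H and 10-H β, 10-ethyl α)
Conditions: [Ir(cod)(PCy3)(py)]PF6 (10 mol %), H2 (1–20 bar), CH2Cl2, rt
Reagents that add atoms: none
Why: hydroxyl-directed homogeneous hydrogenation of the tetrasubstituted allylic alkene delivers both hydrogens syn to the 11β-OH, which should set the cis ring fusion and place the ethyl group cis to C8 without touching the benzyl ethers.

Step 9
Reactants: 13 cis-hydrindanol
Product: 14 tricyclic γ-lactone (O11–C14(=O)–C13H2–C12, cis-fused on the β face)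
Conditions: TFA/CH2Cl2 (1:4), 0 °C → rt
Reagents that add atoms: none
Why: acidolysis of the tert-butyl ester and spontaneous lactonisation of the cis-γ-hydroxy acid should give the cis-fused lactone, the benzyl ethers being acid-stable.

Step 10
Reactants: 14 tricyclic γ-lactone
Product: 15 (13R)-13-hydroxy lactone (hydroxyl on the convex face, cis to 12-H)
Conditions: KN(SiMe3)2, THF, −78 °C; 2-(phenylsulfonyl)-3-phenyloxaziridine, −78 °C; AcOH
Reagents that add atoms: 2-(phenylsulfonyl)-3-phenyloxaziridine, O=S(=O)(N1OC1c1ccccc1)c1ccccc1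
Why: electrophilic hydroxylation of the only available enolate (lactone C13) with a sulfonyloxaziridine should occur on the convex face; the C13 configuration formed here is erased again in step 12.

Step 11
Reactants: 15 (13R)-13-hydroxy lactone
Product: 16 13-O-TBS ether of 15
Conditions: TBSOTf, 2,6-lutidine, CH2Cl2, 0 °C
Reagents that add atoms: tert-butyldimethylsilyl trifluoromethanesulfonate, CC(C)(C)[Si](C)(C)OS(=O)(=O)C(F)(F)F
Why: silylation of the secondary α-hydroxyl gives an ether that tolerates enolate formation and all later steps up to the final fluoride cleavage.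

Step 12
Reactants: 16 13-O-TBS ether
Product: 17 (13S)-13-methyl-13-silyloxy lactone (methyl cis to 12-H, OTBS cis to C9a)
Conditions: LiN(i-Pr)2, THF/DMPU, −78 °C; MeI, −78 → −40 °C
Reagents that add atoms: iodomethane, CI
Why: alkylation of the α-silyloxy lactone enolate from the convex face of the cis-fused bicycle should place the methyl trans to C9a and leave the oxygen cis to it, which is the 13S arrangement of the target (oxygen first, methyl second is the order that gives this epimer).

Step 13
Reactants: 17 (13S)-13-methyl-13-silyloxy lactone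
Product: 18 diol (C3 primary OH, C5 secondary OH)
Conditions: H2 (1 atm), Pd(OH)2/C, EtOAc/EtOH, rt
Reagents that add atoms: none
Why: hydrogenolysis removes both benzyl ethers in one operation now that no alkene is left, leaving the lactone and silyl ether untouched.

Step 14
Reactants: 18 diol
Product: 19 keto aldehyde (C3 aldehyde, C5 ketone)
Conditions: Dess–Martin periodinane (3 equiv), NaHCO3, CH2Cl2, rt
Reagents that add atoms: none
Why: one oxidation converts the primary alcohol into the C3 aldehyde and the secondary alcohol into the C5 ketone required for the key step, the tertiary silyl ether being inert.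

Step 15
Reactants: 20 3-methylfuran-2(5H)-one
Product: 21 3-methyl-2-(trimethylsilyloxy)furan
Conditions: TMSCl, Et3N, CH2Cl2, 0 °C → rt; distillation
Reagents that add atoms: chlorotrimethylsilane, C[Si](C)(C)Cl
Why: O-silylation of the butenolide dienolate gives the aromatic 2-silyloxyfuran, the standard nucleophile for vinylogous aldol additions.

Step 16
Reactants: 19 keto aldehyde; 21 3-methyl-2-(trimethylsilyloxy)furan
Product: 22 hydroxy butenolide (C3 carries (R)-OH and the (S)-4-methyl-5-oxo-2,5-dihydrofuran-2-yl group; 3R,18S, anti)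
Conditions: Cr(salen)SbF6 (cationic complex of trivalent chromium with a binaphthyl-bearing salen ligand, 5 mol %, antipode chosen for the 3R,18S adduct), i-PrOH (1.1 equiv), CH2Cl2, −20 °C
Reagents that add atoms: none
Why: catalytic enantioselective vinylogous Mukaiyama aldol addition of the silyloxyfuran through its C5 to the aldehyde (far more electrophilic than the hindered ketone) should give the anti adduct with catalyst-controlled configuration at C3 and C18, the remote core stereocentres exerting no bias.

Step 17
Reactants: 22 hydroxy butenolide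
Product: 23 hydroxy lactone (3R,18S,20S; (2S,4S)-4-methyl-5-oxotetrahydrofuran-2-yl group)
Conditions: H2 (1 atm), Rh/Al2O3, EtOAc, rt
Reagents that add atoms: none
Why: heterogeneous hydrogenation of the α-methylbutenolide from the face opposite the C18 substituent should give the cis-2,4-disubstituted lactone, with rhodium chosen to avoid allylic C–O hydrogenolysis and ketone reduction.

Step 18
Reactants: 23 hydroxy lactone
Product: 24 azido ketone (3S,18S,20S)
Conditions: PPh3, DIAD, (PhO)2P(O)N3, THF, 0 °C → rt
Reagents that add atoms: diphenylphosphoryl azide, [N-]=[N+]=NP(=O)(Oc1ccccc1)Oc1ccccc1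
Why: Mitsunobu azidation displaces the activated secondary hydroxyl with inversion, turning the 3R alcohol into the 3S azide (threo to O18) that the target needs.

Step 19
Reactants: 24 azido ketone
Product: 25 lactam (13-O-TBS-5-oxo derivative of the target)
Conditions: TiCl4 (4 equiv), CH2Cl2, 0 °C → rt; aq. NaHCO3
Reagents that add atoms: none
Why: TiCl4 activates the C5 ketone, the internal nitrogen of the C3 azide adds to it to give a six-membered azidohydrin (N, C5, C9a, C1, C2, C3), and the C5–C9a bond antiperiplanar to the departing N2 then migrates from carbon to nitrogen, the resulting N-acyl cation collapsing to the lactam. The closest known reaction type is the intramolecular Schmidt reaction of 2-(3-azidopropyl)cyclohexanones to hexahydropyrrolo[1,2-a]azepin-5-ones, including cases in which the migrating α-carbon is quaternary. The pyrrolidine is closed by this 1,2-shift of C9a (ring contraction of the azidohydrin formed by 6-exo-trig addition to the carbonyl) and the azepane arises at the same time by one-atom expansion of the cyclohexanone, so one event forms the N4–C9a bond and both nitrogen rings. No new stereocentre is formed: C9a migrates with retention, so the all-carbon quaternary centre set in step 3 becomes the aza-quaternary centre, and C3 keeps the configuration set in step 18. The selectivity needed is migration of C9a and not of C6 (which would give a bridged lactam); it should be secured by a chair azidohydrin with the C3 lactone substituent and the diazonium group equatorial, which places only C5–C9a antiperiplanar, and by the higher migratory aptitude of the fully substituted carbon. The lactones and the tertiary silyl ether should only coordinate TiCl4 (hence the excess), and the strong Lewis acid compensates for the lower nucleophilicity of the β-oxygenated azide.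

Step 20
Reactants: 25 lactam
Product: 26 thiolactam (5-thioxo analogue of 25)
Conditions: Lawesson's reagent (0.6 equiv), toluene, 80 °C
Reagents that add atoms: Lawesson's reagent, COc1ccc(cc1)P1(=S)SP(=S)(S1)c1ccc(OC)cc1
Why: thionation is much faster for the tertiary lactam than for the two lactones, which singles out the C5 carbonyl for removal.

Step 21
Reactants: 26 thiolactam
Product: 27 13-O-TBS ether of the target
Conditions: Raney Ni, THF/EtOH, rt
Reagents that add atoms: none
Why: reductive desulfurisation of the thiolactam gives the C5 methylene under neutral conditions that should leave both lactones and the C20 stereocentre intact.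

Step 22
Reactants: 27 13-O-TBS ether of the target
Product: 28 CNP0260919.4
Conditions: HF·pyridine, THF/pyridine, 0 °C → rt; aq. NaHCO3
Reagents that add atoms: none
Why: fluoride cleavage of the tertiary silyl ether under buffered, non-basic conditions should release the C13 hydroxyl without opening or epimerising the lactones.

**Compound list**

1 | cyclohexane-1,3-dione | O=C1CCCC(=O)C1 | starting material
2 | 3-(benzyloxy)propanal | O=CCCOCc1ccccc1 | starting material
3 | 2-[3-(benzyloxy)propyl]cyclohexane-1,3-dione | O=C1CCCC(=O)C1CCCOCc1ccccc1 | intermediate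
4 | 1-bromopent-2-yne | CCC#CCBr | starting material
5 | 2-[3-(benzyloxy)propyl]-2-(pent-2-yn-1-yl)cyclohexane-1,3-dione | CCC#CCC1(CCCOCc2ccccc2)C(=O)CCCC1=O | intermediate
6 | (2R,3R)-2-[3-(benzyloxy)propyl]-3-hydroxy-2-(pent-2-yn-1-yl)cyclohexan-1-one (hydroxyl cis to the pentynyl chain) | CCC#CC[C@]1(CCCOCc2ccccc2)[C@H](O)CCCC1=O | intermediate
7 | (2R,3R)-3-(benzyloxy)-2-[3-(benzyloxy)propyl]-2-(pent-2-yn-1-yl)cyclohexan-1-one | CCC#CC[C@]1(CCCOCc2ccccc2)[C@H](OCc2ccccc2)CCCC1=O | intermediate
8 | (2R,3R)-3-(benzyloxy)-2-[3-(benzyloxy)propyl]-2-(2-oxopentyl)cyclohexan-1-one | CCCC(=O)C[C@]1(CCCOCc2ccccc2)[C@H](OCc2ccccc2)CCCC1=O | intermediate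
9 | (7R,7aS)-7-(benzyloxy)-7a-[3-(benzyloxy)propyl]-3-ethyl-1,4,5,6,7,7a-hexahydro-2H-inden-2-one (bicyclic enone C9=C10–C11=O) | CCC1=C2CCC[C@@H](OCc3ccccc3)[C@@]2(CCCOCc3ccccc3)CC1=O | intermediate
10 | tert-butyl bromoacetate | CC(C)(C)OC(=O)CBr | starting material
11 | C12-alkylated enone: 9 with a CH2CO2t-Bu arm on C12, β (cis to the 3-benzyloxypropyl chain) | CCC1=C2CCC[C@@H](OCc3ccccc3)[C@@]2(CCCOCc3ccccc3)[C@H](CC(=O)OC(C)(C)C)C1=O | intermediate
12 | allylic alcohol: 11 with the ketone reduced to 11β-OH, cis to the C12 arm | CCC1=C2CCC[C@@H](OCc3ccccc3)[C@@]2(CCCOCc3ccccc3)[C@H](CC(=O)OC(C)(C)C)[C@@H]1O | intermediate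
13 | cis-hydrindanol: 12 with C9=C10 saturated; 9-H, 10-H, 11-OH, C12 arm and C1 chain β; 10-ethyl and C8 α | CC[C@@H]1[C@@H](O)[C@@H](CC(=O)OC(C)(C)C)[C@]3(CCCOCc4ccccc4)[C@H](OCc4ccccc4)CCC[C@H]13 | intermediate
14 | tricyclic γ-lactone: O11–C14(=O)–C13H2–C12 cis-fused on the β face of the cis-hydrindane; 10α-ethyl, 5-OBn, 9a-(3-benzyloxypropyl) | CC[C@@H]1[C@H]2OC(=O)C[C@H]2[C@]3(CCCOCc4ccccc4)[C@H](OCc4ccccc4)CCC[C@H]13 | intermediate
15 | (13R)-13-hydroxy derivative of 14 (hydroxyl on the convex face, cis to 12-H) | CC[C@@H]1[C@H]2OC(=O)[C@H](O)[C@H]2[C@]3(CCCOCc4ccccc4)[C@H](OCc4ccccc4)CCC[C@H]13 | intermediate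
16 | 13-O-TBS ether of 15 | CC[C@@H]1[C@H]2OC(=O)[C@H](O[Si](C)(C)C(C)(C)C)[C@H]2[C@]3(CCCOCc4ccccc4)[C@H](OCc4ccccc4)CCC[C@H]13 | intermediate
17 | (13S)-13-methyl derivative of 16 (methyl cis to 12-H, OTBS cis to C9a) | CC[C@@H]1[C@H]2OC(=O)[C@@](C)(O[Si](C)(C)C(C)(C)C)[C@H]2[C@]3(CCCOCc4ccccc4)[C@H](OCc4ccccc4)CCC[C@H]13 | intermediate
18 | diol: 17 with both benzyl ethers cleaved (C3 primary OH, C5 secondary OH) | CC[C@@H]1[C@H]2OC(=O)[C@@](C)(O[Si](C)(C)C(C)(C)C)[C@H]2[C@]3(CCCO)[C@H](O)CCC[C@H]13 | intermediate
19 | keto aldehyde: C3 aldehyde and C5 ketone on the lactone-fused cis-hydrindane | CC[C@@H]1[C@H]2OC(=O)[C@@](C)(O[Si](C)(C)C(C)(C)C)[C@H]2[C@]3(CCC=O)C(=O)CCC[C@H]13 | intermediate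
20 | 3-methylfuran-2(5H)-one | CC1=CCOC1=O | starting material
21 | 3-methyl-2-(trimethylsilyloxy)furan | Cc1ccoc1O[Si](C)(C)C | intermediate
22 | hydroxy butenolide: C3 bears (R)-OH and the (S)-4-methyl-5-oxo-2,5-dihydrofuran-2-yl group (3R,18S) | CC[C@@H]1[C@H]2OC(=O)[C@@](C)(O[Si](C)(C)C(C)(C)C)[C@H]2[C@]3(CC[C@@H](O)[C@@H]4C=C(C)C(=O)O4)C(=O)CCC[C@H]13 | intermediate
23 | hydroxy lactone: 22 with the butenolide saturated to the (2S,4S)-4-methyl-5-oxotetrahydrofuran-2-yl group (3R,18S,20S) | CC[C@@H]1[C@H]2OC(=O)[C@@](C)(O[Si](C)(C)C(C)(C)C)[C@H]2[C@]3(CC[C@@H](O)[C@@H]4C[C@H](C)C(=O)O4)C(=O)CCC[C@H]13 | intermediate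
24 | azido ketone: (3S)-azide in place of the hydroxyl of 23 (3S,18S,20S), C5 ketone | CC[C@@H]1[C@H]2OC(=O)[C@@](C)(O[Si](C)(C)C(C)(C)C)[C@H]2[C@]3(CC[C@H](N=[N+]=[N-])[C@@H]4C[C@H](C)C(=O)O4)C(=O)CCC[C@H]13 | intermediate
25 | lactam: 13-O-TBS-5-oxo derivative of the target | CC[C@@H]1[C@H]2OC(=O)[C@@](C)(O[Si](C)(C)C(C)(C)C)[C@H]2[C@]23CC[C@@H]([C@@H]4C[C@H](C)C(=O)O4)N2C(=O)CCC[C@H]13 | intermediate
26 | thiolactam: 5-thioxo analogue of 25 | CC[C@@H]1[C@H]2OC(=O)[C@@](C)(O[Si](C)(C)C(C)(C)C)[C@H]2[C@]23CC[C@@H]([C@@H]4C[C@H](C)C(=O)O4)N2C(=S)CCC[C@H]13 | intermediate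
27 | 13-O-TBS ether of the target | CC[C@@H]1[C@H]2OC(=O)[C@@](C)(O[Si](C)(C)C(C)(C)C)[C@H]2[C@]23CC[C@@H]([C@@H]4C[C@H](C)C(=O)O4)N2CCCC[C@H]13 | intermediate
28 | CNP0260919.4, (3S,9R,9aR,10S,11R,12S,13S,18S,20S) in the locants used here | CC[C@@H]1[C@H]2OC(=O)[C@@](C)(O)[C@H]2[C@]23CC[C@@H]([C@@H]4C[C@H](C)C(=O)O4)N2CCCC[C@H]13 | target

**Step count**

Total: 22 steps. Longest linear sequence: 21 steps (steps 1–14 and 16–22; step 15 prepares the silyloxyfuran).

**Three steps most likely to fail**

Step 3 (desymmetrising reduction). The two chains on C9a are both primary and of similar size, so discrimination between the two enantiotopic carbonyls may be poor; because C5 is oxidised later, a poor diastereomer ratio here becomes poor enantiomeric purity at C9a. The fallback is a classical resolution that sets out from 5 and returns to 6. Compound 5 is mono-reduced without a chiral catalyst (NaBH4, MeOH, −20 °C), the stereoisomer mixture is esterified with (S)-O-methylmandelic acid (DCC, DMAP), the diastereomerically pure (S)-O-methylmandelate ester F1 of 6 is separated by chromatography, and methanolysis (K2CO3, MeOH) returns 6.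

Step 16 (vinylogous aldol). The catalyst must deliver the anti adduct and the correct absolute sense with a functionalised aliphatic aldehyde; erosion of either diastereo- or enantiocontrol would give inseparable side-chain isomers. The fallback builds the side chain from the chiral pool, sets out from 19 and returns to 24. The aldehyde of 19 is methylenated selectively (Ph3P=CH2, THF, −78 °C) to the terminal alkene F2. Cross-metathesis with commercial (S)-2-methylpent-4-enoic acid (second-generation Hoveyda–Grubbs catalyst, CH2Cl2, 40 °C) should give the E-configured unsaturated acid F3. Iodolactonisation under equilibrating conditions (I2, MeCN, 0 °C) should give, by anti addition, the cis-2,4-disubstituted iodolactone F4. Displacement of iodide with NaN3 in DMF, with inversion at C3, rejoins the route at 24.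

Step 19 (Schmidt ring expansion). The β-oxygenated azide may add too slowly to the hindered ketone, or C6 may migrate in place of C9a to give a bridged lactam. The fallback forms N4–C9a by a Beckmann rearrangement, sets out from 23 and returns to 25. NH2OH·HCl/NaOAc should give the E-oxime F5 (hydroxyl anti to the quaternary carbon). MsCl/Et3N gives the bis-mesylate F6, which on warming in aqueous THF should rearrange, with migration of the anti C9a, to the N-unsubstituted caprolactam mesylate F7. KN(SiMe3)2 then closes the pyrrolidine by N-alkylation at C3 with inversion to give 25.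

**Further compounds**

F1 | step 3 | (1R,2R)-2-[3-(benzyloxy)propyl]-3-oxo-2-(pent-2-yn-1-yl)cyclohexyl (S)-2-methoxy-2-phenylacetate | CCC#CC[C@]1(CCCOCc2ccccc2)[C@H](OC(=O)[C@@H](OC)c2ccccc2)CCCC1=O
F2 | step 16 | terminal alkene: 19 with the C3 aldehyde converted to CH=CH2 (but-3-enyl chain on C9a) | CC[C@@H]1[C@H]2OC(=O)[C@@](C)(O[Si](C)(C)C(C)(C)C)[C@H]2[C@]3(CCC=C)C(=O)CCC[C@H]13
F3 | step 16 | (E)-unsaturated acid: C3=C18 alkene carrying the (S)-2-methylpropanoic acid terminus (20S) | CC[C@@H]1[C@H]2OC(=O)[C@@](C)(O[Si](C)(C)C(C)(C)C)[C@H]2[C@]3(CC/C=C/C[C@H](C)C(=O)O)C(=O)CCC[C@H]13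
F4 | step 16 | iodolactone: (3R)-iodide in place of the hydroxyl of 23 (3R,18S,20S) | CC[C@@H]1[C@H]2OC(=O)[C@@](C)(O[Si](C)(C)C(C)(C)C)[C@H]2[C@]3(CC[C@@H](I)[C@@H]4C[C@H](C)C(=O)O4)C(=O)CCC[C@H]13
F5 | step 19 | E-oxime of 23 at C5 (hydroxyl anti to C9a) | CC[C@@H]1[C@H]2OC(=O)[C@@](C)(O[Si](C)(C)C(C)(C)C)[C@H]2[C@]3(CC[C@@H](O)[C@@H]4C[C@H](C)C(=O)O4)/C(=N/O)CCC[C@H]13
F6 | step 19 | bis-mesylate of F5 (oxime O-mesylate and C3 O-mesylate) | CC[C@@H]1[C@H]2OC(=O)[C@@](C)(O[Si](C)(C)C(C)(C)C)[C@H]2[C@]3(CC[C@@H](OS(C)(=O)=O)[C@@H]4C[C@H](C)C(=O)O4)/C(=N/OS(C)(=O)=O)CCC[C@H]13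
F7 | step 19 | N-unsubstituted caprolactam (N on C9a, C5=O) bearing the C3 mesylate | CC[C@@H]1[C@H]2OC(=O)[C@@](C)(O[Si](C)(C)C(C)(C)C)[C@H]2[C@]3(CC[C@@H](OS(C)(=O)=O)[C@@H]4C[C@H](C)C(=O)O4)NC(=O)CCC[C@H]13
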